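**Strategy.** Everything rests on cutting ring C at C3–C4 and O1–C2 and ring A at C8a–C4a, which leads back to a squarate-derived allenylcyclobutenone and a ring-B styryl ether. The key step exploits the hexasubstituted ring A: its like oxygens at C7 and C8 sit between the para pair C6–O and C8a–O, the footprint of a symmetric squarate, and O1–C8a–C4a–C4 is an o-quinone methide heterodiene. In one pot, thermolysis expands the four-membered ring into ring A and the quinone methide so released captures the enol ether, closing ring C with ring B on C3. The precursor is racemic 4-methoxy-4-(1-benzyloxyallenyl)-2,3-bis(benzyloxy)cyclobutenone, carrying the future C6 methyl ether on its carbinol oxygen.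

Key step: step 6

Remarks on the chemistry:
- Compounds 13 to 15 are carried as racemic mixtures of diastereomers, and 10 as an E/Z mixture.
- Allenes 4 and 7 and enol ether 10 are assumed to be acid-labile and are purified on base-washed silica.
- The 5,8-dihydroxy (hydroquinone-type) ring A of the target is assumed to be air-sensitive, so step 9 is worked up with exclusion of oxygen.

Step 1
Reactants: 1 squaric acid
Product: 2 dibenzyl squarate
Conditions: BnOH (2.5 equiv), toluene, reflux, Dean–Stark
Reagents that add atoms: benzyl alcohol, OCc1ccccc1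
Why: Acid-autocatalysed Fischer-type esterification of the vinylogous diacid, driven by azeotropic removal of water as for other dialkyl squarates; no stereocentre is formed.

Step 2
Reactants: 3 benzyl propargyl ether
Product: 4 benzyloxyallene
Conditions: KOtBu (0.3 equiv), THF, 0 °C to rt
Reagents that add atoms: none
Why: Base-catalysed propargyl-to-allenyl prototropic isomerization, which should stop at the oxygen-conjugated alkoxyallene under catalytic alkoxide.

Step 3
Reactants: 4 benzyloxyallene; 2 dibenzyl squarate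
Product: 7 4-[1-(benzyloxy)propa-1,2-dien-1-yl]-2,3-bis(benzyloxy)-4-methoxycyclobut-2-en-1-one (racemic), via 1-lithio-1-(benzyloxy)allene 5 (not isolated), via lithium cyclobutenolate adduct 6 (not isolated)
Conditions: 4, n-BuLi, THF, −78 to −40 °C; cannulated into 2, THF, −78 °C; MeOTf, −78 to −20 °C
Reagents that add atoms: methyl trifluoromethanesulfonate, COS(=O)(=O)C(F)(F)F
Why: α-Lithiation of the alkoxyallene at its oxygen-bearing carbon, 1,2-addition of the organolithium to one of the two equivalent squarate carbonyls and Williamson-type O-methylation of the tertiary lithium alkoxide by the triflate should deliver 7; the quaternary carbinol centre forms racemic, which is harmless because it becomes sp2 in step 6.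

Step 4
Reactants: 8 3-hydroxy-4,5-dimethoxybenzaldehyde
Product: 9 3-(benzyloxy)-4,5-dimethoxybenzaldehyde
Conditions: BnBr, K2CO3, DMF, rt
Reagents that add atoms: benzyl bromide, BrCc1ccccc1
Why: Williamson etherification of the phenoxide, which the aldehyde tolerates.

Step 5
Reactants: 9 3-(benzyloxy)-4,5-dimethoxybenzaldehyde
Product: 10 1-(benzyloxy)-2,3-dimethoxy-5-(2-methoxyethenyl)benzene (E/Z mixture)
Conditions: Ph3P(CH2OMe)Cl, KOtBu, THF, 0 °C to rt
Reagents that add atoms: (methoxymethyl)triphenylphosphonium chloride, COC[P+](c1ccccc1)(c1ccccc1)c1ccccc1.[Cl-]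
Why: Wittig methoxymethylenation of the aromatic aldehyde; the alkene geometry is left unseparated because it is erased in step 8.

Step 6
Reactants: 7 4-[1-(benzyloxy)propa-1,2-dien-1-yl]-2,3-bis(benzyloxy)-4-methoxycyclobut-2-en-1-one; 10 1-(benzyloxy)-2,3-dimethoxy-5-(2-methoxyethenyl)benzene
Product: 13 5,7,8-tris(benzyloxy)-3-[3-(benzyloxy)-4,5-dimethoxyphenyl]-2,6-dimethoxychroman (2-methoxyisoflavan; diastereomer mixture), via allenyl vinylketene 11 (not isolated), via o-quinone methide 12 (not isolated)
Conditions: 10 (3 equiv), toluene, 110 °C, slow addition of 7, argon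
Reagents that add atoms: none
Why: Heating opens the cyclobutenone by conrotatory 4π electrocyclic ring opening, the C4 methoxy donor rotating outward so that the allenyl group lies cis to the ketene in 11; 6π electrocyclization of the ketene carbon onto the central allene carbon then forms the C8a–C4a bond and closes ring A as o-quinone methide 12 without any hydrogen shift. The heterodiene O=C8a–C4a=C4 of 12 adds enol ether 10 in an inverse-electron-demand hetero-Diels–Alder (4+2) cycloaddition that forms C4–C3 and O1–C2, closes ring C and restores the aromaticity of ring A. The closest known reaction type is the Moore-type thermolysis of 4-allenylcyclobutenones to o-quinone methides with in situ trapping by enol ethers to 2-alkoxychromans. The stereocentres at C2 and C3 arise as a mixture (endo/exo approach, both alkene isomers of 10) under no control, which is acceptable because step 8 removes both. The regiochemistry needed (ring B on C3) is secured by the methoxy donor of 10, which makes the aryl-bearing carbon the nucleophilic terminus that bonds to the electrophilic C4 methylene while the C8a oxygen bonds to the incipient oxocarbenium carbon; cross reaction over self-condensation of 12 is secured by excess 10 and slow addition of 7. The ring-A pattern is fixed by the symmetric squarate core, the methylated carbinol oxygen becoming the C6 ether and the ketene oxygen becoming O1, so the isomeric 5,6,7-trioxygenated chromone cannot arise.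

Step 7
Reactants: 13 5,7,8-tris(benzyloxy)-3-[3-(benzyloxy)-4,5-dimethoxyphenyl]-2,6-dimethoxychroman
Product: 14 5,7,8-tris(benzyloxy)-3-[3-(benzyloxy)-4,5-dimethoxyphenyl]-2,6-dimethoxychroman-4-ol (diastereomer mixture)
Conditions: DDQ (1.2 equiv), CH2Cl2/pH 7 phosphate buffer (10:1), 0 °C to rt
Reagents that add atoms: water, O
Why: Benzylic C–H oxidation by hydride abstraction with DDQ: the C4 cation is stabilized by O1 and by the C5 and C7 benzyloxy groups and is captured by water, whereas the benzyl ether methylenes and ring B offer no comparably stabilized cation; the C4 centre forms unselectively and is removed in step 8.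

Step 8
Reactants: 14 5,7,8-tris(benzyloxy)-3-[3-(benzyloxy)-4,5-dimethoxyphenyl]-2,6-dimethoxychroman-4-ol
Product: 16 5,7,8-tris(benzyloxy)-3-[3-(benzyloxy)-4,5-dimethoxyphenyl]-6-methoxy-4H-chromen-4-one, via 2-methoxyisoflavan-4-one 15 (not isolated)
Conditions: Dess–Martin periodinane, pyridine, CH2Cl2, 0 °C to rt; then DBU, rt
Reagents that add atoms: none
Why: Dess–Martin oxidation of the secondary benzylic alcohol gives ketone 15, whose acidic C3–H allows DBU-mediated E1cB loss of methoxide from the C2 acetal carbon, driven by formation of the 4-pyranone ring; all three stereocentres vanish.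

Step 9
Reactants: 16 5,7,8-tris(benzyloxy)-3-[3-(benzyloxy)-4,5-dimethoxyphenyl]-6-methoxy-4H-chromen-4-one
Product: 17 5,7,8-trihydroxy-3-(3-hydroxy-4,5-dimethoxyphenyl)-6-methoxy-4H-chromen-4-one (target)
Conditions: H2 (1 atm), 10% Pd/C, degassed EtOAc/MeOH, rt; filtration under argon
Reagents that add atoms: none
Why: Heterogeneous palladium-catalysed hydrogenolysis of the four aryl benzyl ethers; the conjugated C2=C3 bond of the isoflavone and the methyl ethers should be inert under these mild conditions, and no stereocentre is present.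

**Compound list**

1 | squaric acid | O=C1C(O)=C(O)C1=O | starting material
2 | dibenzyl squarate, 3,4-bis(benzyloxy)cyclobut-3-ene-1,2-dione | O=C1C(=O)C(OCc2ccccc2)=C1OCc1ccccc1 | intermediate
3 | benzyl propargyl ether | C#CCOCc1ccccc1 | starting material
4 | benzyloxyallene | C=C=COCc1ccccc1 | intermediate
5 | 1-lithio-1-(benzyloxy)allene | [Li]C(=C=C)OCc1ccccc1 | intermediate (not isolated)
6 | lithium 1-[1-(benzyloxy)propa-1,2-dien-1-yl]-2,3-bis(benzyloxy)-4-oxocyclobut-2-en-1-olate, racemic | [Li]OC1(C(=C=C)OCc2ccccc2)C(=O)C(OCc2ccccc2)=C1OCc1ccccc1 | intermediate (not isolated)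
7 | 4-[1-(benzyloxy)propa-1,2-dien-1-yl]-2,3-bis(benzyloxy)-4-methoxycyclobut-2-en-1-one, racemic | C=C=C(OCc1ccccc1)C1(OC)C(=O)C(OCc2ccccc2)=C1OCc1ccccc1 | intermediate
8 | 3-hydroxy-4,5-dimethoxybenzaldehyde | COc1cc(C=O)cc(O)c1OC | starting material
9 | 3-(benzyloxy)-4,5-dimethoxybenzaldehyde | COc1cc(C=O)cc(OCc2ccccc2)c1OC | intermediate
10 | 1-(benzyloxy)-2,3-dimethoxy-5-(2-methoxyethenyl)benzene, E/Z mixture | COC=Cc1cc(OC)c(OC)c(OCc2ccccc2)c1 | intermediate
11 | (3Z)-2,3,5-tris(benzyloxy)-4-methoxyhepta-1,3,5,6-tetraen-1-one (allenyl vinylketene) | O=C=C(OCc1ccccc1)/C(OCc1ccccc1)=C(OC)\C(OCc1ccccc1)=C=C | intermediate (not isolated)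
12 | 2,3,5-tris(benzyloxy)-4-methoxy-6-methylidenecyclohexa-2,4-dien-1-one (o-quinone methide) | C=C1C(=O)C(OCc2ccccc2)=C(OCc2ccccc2)C(OC)=C1OCc1ccccc1 | intermediate (not isolated)
13 | 5,7,8-tris(benzyloxy)-3-[3-(benzyloxy)-4,5-dimethoxyphenyl]-2,6-dimethoxychroman, racemic mixture of C2/C3 diastereomers | COC1Oc2c(OCc3ccccc3)c(OCc3ccccc3)c(OC)c(OCc3ccccc3)c2CC1c1cc(OC)c(OC)c(OCc2ccccc2)c1 | intermediate
14 | 5,7,8-tris(benzyloxy)-3-[3-(benzyloxy)-4,5-dimethoxyphenyl]-2,6-dimethoxychroman-4-ol, racemic mixture of diastereomers | COC1Oc2c(OCc3ccccc3)c(OCc3ccccc3)c(OC)c(OCc3ccccc3)c2C(O)C1c1cc(OC)c(OC)c(OCc2ccccc2)c1 | intermediate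
15 | 5,7,8-tris(benzyloxy)-3-[3-(benzyloxy)-4,5-dimethoxyphenyl]-2,6-dimethoxychroman-4-one, racemic mixture of diastereomers | COC1Oc2c(OCc3ccccc3)c(OCc3ccccc3)c(OC)c(OCc3ccccc3)c2C(=O)C1c1cc(OC)c(OC)c(OCc2ccccc2)c1 | intermediate (not isolated)
16 | 5,7,8-tris(benzyloxy)-3-[3-(benzyloxy)-4,5-dimethoxyphenyl]-6-methoxy-4H-chromen-4-one | COc1cc(-c2coc3c(OCc4ccccc4)c(OCc4ccccc4)c(OC)c(OCc4ccccc4)c3c2=O)cc(OCc2ccccc2)c1OC | intermediate
17 | 5,7,8-trihydroxy-3-(3-hydroxy-4,5-dimethoxyphenyl)-6-methoxy-4H-chromen-4-one | COc1cc(-c2coc3c(O)c(O)c(OC)c(O)c3c2=O)cc(O)c1OC | target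

**Totals.** Total step count: 9. Longest linear sequence: 6 steps (for example steps 1, 3, 6, 7, 8, 9).

**Steps most likely to fail**

Step 6. The transient quinone methide 12 may self-condense faster than it is intercepted by the hindered, conjugated 1,2-disubstituted enol ether.
- The fallback sets out from 10 and 7 and returns at 13.
- Enol ether 10 would be hydrolysed (oxalic acid, wet THF) to (3-benzyloxy-4,5-dimethoxyphenyl)acetaldehyde F1.
- F1 would be condensed with morpholine (toluene, MgSO4) to the E-enamine 4-[2-(3-benzyloxy-4,5-dimethoxyphenyl)ethenyl]morpholine F2, a far stronger π-nucleophile than 10.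
- Slow-addition thermolysis of 7 in the presence of F2 should give, through 11 and 12, the 2-morpholino isoflavan 4-{5,7,8-tris(benzyloxy)-3-[3-(benzyloxy)-4,5-dimethoxyphenyl]-6-methoxychroman-2-yl}morpholine F3. This is the known cycloaddition of o-quinone methides with enamines to 2-aminochromans.
- Acid-catalysed exchange of the aminal nitrogen for methanol (camphorsulfonic acid, MeOH, rt) would then deliver 13.

Step 7. The C4 cation may lose the C3 proton, or the product alcohol may re-ionize under the acidic hydroquinone by-product, so that dehydrogenation and over-oxidation compete with hydration.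
- The fallback sets out from 13 and returns at 14; it turns the elimination into the intended path.
- DDQ (1.05 equiv) in dry dioxane should dehydrogenate 13 to the 2-methoxyisoflav-3-ene 5,7,8-tris(benzyloxy)-3-[3-(benzyloxy)-4,5-dimethoxyphenyl]-2,6-dimethoxy-2H-chromene F4.
- Hydroboration with BH3·SMe2 in THF is expected to place boron on the less substituted benzylic C4, giving the C4 alkylborane F5.
- Oxidation with NaBO3 in aqueous THF would give alcohol 14.

Step 3. O-Methylation of the congested tertiary lithium alkoxide may be slow, and on warming the alkoxide may revert to its components, ring-open or cyclize onto the allene.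
- The fallback sets out from alkoxide 6 (generated as in step 3) and returns at 13; it moves the methylation to the phenol stage.
- Quenching 6 at −78 °C with Et3SiCl should give the silyl ether 4-[1-(benzyloxy)propa-1,2-dien-1-yl]-2,3-bis(benzyloxy)-4-(triethylsilyloxy)cyclobut-2-en-1-one F6.
- Thermolysis of F6 with 10 as in step 6 should pass through the silyloxy vinylketene (3Z)-2,3,5-tris(benzyloxy)-4-(triethylsilyloxy)hepta-1,3,5,6-tetraen-1-one F7 and the silyloxy quinone methide 2,3,5-tris(benzyloxy)-6-methylidene-4-(triethylsilyloxy)cyclohexa-2,4-dien-1-one F8. The silyloxy group rotates outward as the methoxy group does.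
- The cycloadduct would be the 6-silyloxy isoflavan 5,7,8-tris(benzyloxy)-3-[3-(benzyloxy)-4,5-dimethoxyphenyl]-2-methoxy-6-(triethylsilyloxy)chroman F9.
- Desilylation (Bu4NF, THF, 0 °C) would give the phenol 5,7,8-tris(benzyloxy)-3-[3-(benzyloxy)-4,5-dimethoxyphenyl]-2-methoxychroman-6-ol F10.
- Routine O-methylation (MeI, K2CO3, DMF) would then give 13.

Further compounds
F1 | step 6 | (3-benzyloxy-4,5-dimethoxyphenyl)acetaldehyde | O=CCc1cc(OC)c(OC)c(OCc2ccccc2)c1
F2 | step 6 | 4-[(E)-2-(3-benzyloxy-4,5-dimethoxyphenyl)ethenyl]morpholine | COc1cc(/C=C/N2CCOCC2)cc(OCc2ccccc2)c1OC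
F3 | step 6 | 4-{5,7,8-tris(benzyloxy)-3-[3-(benzyloxy)-4,5-dimethoxyphenyl]-6-methoxychroman-2-yl}morpholine, racemic diastereomer mixture | COc1cc(C2Cc3c(OCc4ccccc4)c(OC)c(OCc4ccccc4)c(OCc4ccccc4)c3OC2N2CCOCC2)cc(OCc2ccccc2)c1OC
F4 | step 7 | 5,7,8-tris(benzyloxy)-3-[3-(benzyloxy)-4,5-dimethoxyphenyl]-2,6-dimethoxy-2H-chromene, racemic | COC1Oc2c(OCc3ccccc3)c(OCc3ccccc3)c(OC)c(OCc3ccccc3)c2C=C1c1cc(OC)c(OC)c(OCc2ccccc2)c1
F5 | step 7 | C4 alkylborane of F4 (drawn as the monoalkylborane), diastereomer mixture | COC1Oc2c(OCc3ccccc3)c(OCc3ccccc3)c(OC)c(OCc3ccccc3)c2C(B)C1c1cc(OC)c(OC)c(OCc2ccccc2)c1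
F6 | step 3 | 4-[1-(benzyloxy)propa-1,2-dien-1-yl]-2,3-bis(benzyloxy)-4-(triethylsilyloxy)cyclobut-2-en-1-one, racemic | C=C=C(OCc1ccccc1)C1(O[Si](CC)(CC)CC)C(=O)C(OCc2ccccc2)=C1OCc1ccccc1
F7 | step 3 | (3Z)-2,3,5-tris(benzyloxy)-4-(triethylsilyloxy)hepta-1,3,5,6-tetraen-1-one | O=C=C(OCc1ccccc1)/C(OCc1ccccc1)=C(O[Si](CC)(CC)CC)\C(OCc1ccccc1)=C=C
F8 | step 3 | 2,3,5-tris(benzyloxy)-6-methylidene-4-(triethylsilyloxy)cyclohexa-2,4-dien-1-one | C=C1C(=O)C(OCc2ccccc2)=C(OCc2ccccc2)C(O[Si](CC)(CC)CC)=C1OCc1ccccc1
F9 | step 3 | 5,7,8-tris(benzyloxy)-3-[3-(benzyloxy)-4,5-dimethoxyphenyl]-2-methoxy-6-(triethylsilyloxy)chroman, racemic diastereomer mixture | COC1Oc2c(OCc3ccccc3)c(OCc3ccccc3)c(O[Si](CC)(CC)CC)c(OCc3ccccc3)c2CC1c1cc(OC)c(OC)c(OCc2ccccc2)c1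
F10 | step 3 | 5,7,8-tris(benzyloxy)-3-[3-(benzyloxy)-4,5-dimethoxyphenyl]-2-methoxychroman-6-ol, racemic diastereomer mixture | COC1Oc2c(OCc3ccccc3)c(OCc3ccccc3)c(O)c(OCc3ccccc3)c2CC1c1cc(OC)c(OC)c(OCc2ccccc2)c1
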